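**Plan**

- Retrosynthesis: first cut the ester C–O bond between the C3 CH2–O arm and the caffeoyl group. Then cut, in one operation, the oxolane C3–C4 bond, the O–H of the C3 arm and the benzylic C–H of the C4 arm, which unravels the ring to an epoxy cinnamyl ether. Then cut the ether bond O1–C5, and finally the oxirane and the C2–vinyl bond back to vanillin.
- Enabling feature: in the oxolane (O1, C2–C5), C3 bears a CH2–O arm and C4 bears an ArCH2 arm, and the two are linked through C2–O1–C5. C3 is therefore the radical carbon of a reductively opened terminal oxirane, and C4 is the inner carbon of an aryl-substituted allyl ether, set up for 5-exo closure to a benzylic radical.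
- Forward order: vanillin → aryl vinyl carbinol → resolved epoxy alcohol; methyl ferulate → cinnamyl bromide; Williamson ether; radical closure of the only ring made in the route; esterification with silylated caffeic acid; one fluoride deprotection.
- Stereochemistry: C2 comes from the tartrate-controlled kinetic resolution (step 3). C3 and C4 come from the chair-like transition state of the radical closure under control of C2 (2,3-trans, 3,4-cis). The E alkene of the caffeate comes from caffeic acid.
- Protecting groups: the primary hydroxyl is released only in the key step, so it is the sole free hydroxyl at the acylation. All four phenols are silyl ethers and are removed together at the end.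

Key step: step 8

Assumption: the usual facial rule of the titanium–tartrate epoxidation is taken to hold for the aryl vinyl carbinol 3, so that L-(+)-diisopropyl tartrate consumes the (R)-enantiomer. The oxirane configuration of 4 and 9 has no consequence, because that carbon becomes a planar radical in step 8.

**Route**

Step 1
Reactants: 1 vanillin
Product: 2 3-methoxy-4-(triisopropylsilyloxy)benzaldehyde
Conditions: TIPSCl, imidazole, DMF, rt
Reagents that add atoms: triisopropylsilyl chloride CC(C)[Si](Cl)(C(C)C)C(C)C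
Why: Imidazole-promoted O-silylation of the phenol gives an aryl silyl ether that should tolerate the Grignard, hydride, alkoxide and radical steps that follow.

Step 2
Reactants: 2 3-methoxy-4-(triisopropylsilyloxy)benzaldehyde
Product: 3 (±)-1-[3-methoxy-4-(triisopropylsilyloxy)phenyl]prop-2-en-1-ol
Conditions: CH2=CHMgBr, THF, −78 to 0 °C; then H2O
Reagents that add atoms: vinylmagnesium bromide C=C[Mg]Br
Why: Grignard 1,2-addition to the aldehyde gives the racemic secondary allylic alcohol needed for the resolution.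

Step 3
Reactants: 3 (±)-1-[3-methoxy-4-(triisopropylsilyloxy)phenyl]prop-2-en-1-ol
Product: 4 (S)-[3-methoxy-4-(triisopropylsilyloxy)phenyl][(2R)-oxiran-2-yl]methanol
Conditions: Ti(OiPr)4 (0.2 equiv), L-(+)-diisopropyl tartrate (0.25 equiv), t-BuOOH (0.45 equiv), 4 Å MS, CH2Cl2, −20 °C
Reagents that add atoms: tert-butyl hydroperoxide CC(C)(C)OO
Why: In this Sharpless kinetic resolution the (R)-enantiomer of 3 should be epoxidized much faster, on the alkene face syn to the titanium-bound hydroxyl, to give the erythro epoxy alcohol and so fix the carbinol center that becomes C2; the (S)-enantiomer stays behind as allylic alcohol and is removed by chromatography.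

Step 4
Reactants: 5 methyl (E)-ferulate
Product: 6 methyl (2E)-3-[3-methoxy-4-(triisopropylsilyloxy)phenyl]prop-2-enoate
Conditions: TIPSCl, imidazole, DMF, rt
Reagents that add atoms: triisopropylsilyl chloride CC(C)[Si](Cl)(C(C)C)C(C)C
Why: Imidazole-promoted O-silylation masks the phenol with the same group as in the other half.

Step 5
Reactants: 6 methyl (2E)-3-[3-methoxy-4-(triisopropylsilyloxy)phenyl]prop-2-enoate
Product: 7 (2E)-3-[3-methoxy-4-(triisopropylsilyloxy)phenyl]prop-2-en-1-ol
Conditions: i-Bu2AlH (2.5 equiv), CH2Cl2, −78 °C; Rochelle salt work-up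
Reagents that add atoms: none
Why: 1,2-Reduction of the enoate with i-Bu2AlH should give the allylic alcohol with the E alkene intact.

Step 6
Reactants: 7 (2E)-3-[3-methoxy-4-(triisopropylsilyloxy)phenyl]prop-2-en-1-ol
Product: 8 {4-[(1E)-3-bromoprop-1-en-1-yl]-2-methoxyphenoxy}triisopropylsilane
Conditions: CBr4, PPh3, CH2Cl2, −20 to 0 °C; used at once
Reagents that add atoms: carbon tetrabromide BrC(Br)(Br)Br
Why: The Appel reaction converts the primary allylic alcohol into the bromide under neutral conditions, which suits an acid-labile electron-rich cinnamyl system.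

Step 7
Reactants: 4 (S)-[3-methoxy-4-(triisopropylsilyloxy)phenyl][(2R)-oxiran-2-yl]methanol; 8 {4-[(1E)-3-bromoprop-1-en-1-yl]-2-methoxyphenoxy}triisopropylsilane
Product: 9 (2R)-2-[(S)-[3-methoxy-4-(triisopropylsilyloxy)phenyl]{[(2E)-3-[3-methoxy-4-(triisopropylsilyloxy)phenyl]prop-2-en-1-yl]oxy}methyl]oxirane
Conditions: NaH, THF, 0 °C; then 8, Bu4NI (cat.), 0 °C to rt
Reagents that add atoms: none
Why: Williamson etherification by SN2 attack of the sodium alkoxide on the primary allylic bromide forms the O1–C5 bond without touching the carbinol stereocenter; low temperature and an aprotic medium should suppress Payne rearrangement.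

Step 8
Reactants: 9 (2R)-2-[(S)-[3-methoxy-4-(triisopropylsilyloxy)phenyl]{[(2E)-3-[3-methoxy-4-(triisopropylsilyloxy)phenyl]prop-2-en-1-yl]oxy}methyl]oxirane
Product: 11 [(2R,3S,4S)-2-[3-methoxy-4-(triisopropylsilyloxy)phenyl]-4-{[3-methoxy-4-(triisopropylsilyloxy)phenyl]methyl}oxolan-3-yl]methanol, via dititanated oxolane 10 (not isolated)
Conditions: Cp2TiCl2 (2.5 equiv), Zn, THF, rt (gives Cp2TiCl); added slowly to 9 (0.02 M, THF), rt; then 1 M HCl, 0 °C
Reagents that add atoms: none
Why: Cp2TiCl (trivalent titanium) transfers one electron to the oxirane of 9, whose more substituted C–O bond breaks to leave a secondary carbon radical at the future C3 that already bears the CH2–O–Ti arm; this radical adds to the inner alkene carbon of the cinnamyl ether (future C4), and the benzylic radical so formed is reduced by a second Cp2TiCl (10) and protonated on work-up to the arylmethyl arm. The closest known reaction type is the reductive epoxide-opening radical cyclization of epoxy alkenes with Cp2TiCl (Nugent–RajanBabu reaction), here on an epoxy allyl ether. The oxolane ring closes in the 5-exo-trig mode. C3 and C4 are set in a chair-like Beckwith–Houk transition state under control of the existing C2 center: the C2 aryl sits pseudo-equatorial and ends trans to the new C4 arm, and the CH2O–Ti arm on the radical carbon ends cis to the C4 arm and therefore trans to the C2 aryl, while the oxirane stereocenter is erased in the planar radical. The step needs ring closure to outrun reduction of the first radical by Cp2TiCl (which would end in deoxygenation) and needs opening toward the secondary radical; the fast closure onto a styrene-type acceptor, slow addition of the reagent at high dilution, and the preference of titanium for the oxygen at the less hindered terminus should secure both.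

Step 9
Reactants: 12 caffeic acid
Product: 14 (2E)-3-[3,4-bis(tert-butyldimethylsilyloxy)phenyl]prop-2-enoic acid, via tris-silylated caffeate 13 (not isolated)
Conditions: TBSCl (3.5 equiv), imidazole, DMF, rt; then AcOH–THF–H2O, rt
Reagents that add atoms: tert-butyldimethylsilyl chloride CC(C)(C)[Si](C)(C)Cl
Why: Exhaustive silylation followed by mild aqueous acid should cleave only the labile silyl ester and leave both aryl silyl ethers in place.

Step 10
Reactants: 11 [(2R,3S,4S)-2-[3-methoxy-4-(triisopropylsilyloxy)phenyl]-4-{[3-methoxy-4-(triisopropylsilyloxy)phenyl]methyl}oxolan-3-yl]methanol; 14 (2E)-3-[3,4-bis(tert-butyldimethylsilyloxy)phenyl]prop-2-enoic acid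
Product: 15 [(2R,3S,4S)-2-[3-methoxy-4-(triisopropylsilyloxy)phenyl]-4-{[3-methoxy-4-(triisopropylsilyloxy)phenyl]methyl}oxolan-3-yl]methyl (2E)-3-[3,4-bis(tert-butyldimethylsilyloxy)phenyl]prop-2-enoate
Conditions: EDC·HCl, DMAP, CH2Cl2, 0 °C to rt
Reagents that add atoms: none
Why: Steglich esterification acylates the only free hydroxyl of 11 under neutral conditions that leave the benzylic ether and the silyl ethers alone.

Step 11
Reactants: 15 [(2R,3S,4S)-2-[3-methoxy-4-(triisopropylsilyloxy)phenyl]-4-{[3-methoxy-4-(triisopropylsilyloxy)phenyl]methyl}oxolan-3-yl]methyl (2E)-3-[3,4-bis(tert-butyldimethylsilyloxy)phenyl]prop-2-enoate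
Product: 16 [(2R,3S,4S)-2-(4-hydroxy-3-methoxyphenyl)-4-[(4-hydroxy-3-methoxyphenyl)methyl]oxolan-3-yl]methyl (2E)-3-(3,4-dihydroxyphenyl)prop-2-enoate
Conditions: Bu4NF, AcOH, THF, 0 °C, degassed
Reagents that add atoms: none
Why: Fluoride cleavage of the four aryl silyl ethers, buffered with acetic acid, should spare the cinnamate ester, the catechol and the acid-sensitive 2-aryl oxolane.

**Compound list**

1 | vanillin (4-hydroxy-3-methoxybenzaldehyde) | COc1cc(C=O)ccc1O | starting material
2 | 3-methoxy-4-(triisopropylsilyloxy)benzaldehyde | COc1cc(C=O)ccc1O[Si](C(C)C)(C(C)C)C(C)C | intermediate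
3 | (±)-1-[3-methoxy-4-(triisopropylsilyloxy)phenyl]prop-2-en-1-ol | COc1cc(C(O)C=C)ccc1O[Si](C(C)C)(C(C)C)C(C)C | intermediate
4 | (S)-[3-methoxy-4-(triisopropylsilyloxy)phenyl][(2R)-oxiran-2-yl]methanol | C1O[C@H]1[C@@H](O)c1ccc(O[Si](C(C)C)(C(C)C)C(C)C)c(OC)c1 | intermediate
5 | methyl (E)-ferulate, methyl (2E)-3-(4-hydroxy-3-methoxyphenyl)prop-2-enoate | COC(=O)/C=C/c1ccc(O)c(OC)c1 | starting material
6 | methyl (2E)-3-[3-methoxy-4-(triisopropylsilyloxy)phenyl]prop-2-enoate | COC(=O)/C=C/c1ccc(O[Si](C(C)C)(C(C)C)C(C)C)c(OC)c1 | intermediate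
7 | (2E)-3-[3-methoxy-4-(triisopropylsilyloxy)phenyl]prop-2-en-1-ol | OC/C=C/c1ccc(O[Si](C(C)C)(C(C)C)C(C)C)c(OC)c1 | intermediate
8 | {4-[(1E)-3-bromoprop-1-en-1-yl]-2-methoxyphenoxy}triisopropylsilane | BrC/C=C/c1ccc(O[Si](C(C)C)(C(C)C)C(C)C)c(OC)c1 | intermediate
9 | (2R)-2-[(S)-[3-methoxy-4-(triisopropylsilyloxy)phenyl]{[(2E)-3-[3-methoxy-4-(triisopropylsilyloxy)phenyl]prop-2-en-1-yl]oxy}methyl]oxirane | C1O[C@H]1[C@@H](OC/C=C/c1ccc(O[Si](C(C)C)(C(C)C)C(C)C)c(OC)c1)c1ccc(O[Si](C(C)C)(C(C)C)C(C)C)c(OC)c1 | intermediate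
10 | dititanated oxolane: the cyclized product carrying Cp2TiCl on the C3 CH2–O oxygen and on the benzylic carbon of the C4 arm (benzylic configuration undefined) | COc1cc(C([Ti](Cl)(C2C=CC=C2)C2C=CC=C2)[C@@H]2CO[C@@H](c3ccc(O[Si](C(C)C)(C(C)C)C(C)C)c(OC)c3)[C@@H]2CO[Ti](Cl)(C2C=CC=C2)C2C=CC=C2)ccc1O[Si](C(C)C)(C(C)C)C(C)C | intermediate
11 | [(2R,3S,4S)-2-[3-methoxy-4-(triisopropylsilyloxy)phenyl]-4-{[3-methoxy-4-(triisopropylsilyloxy)phenyl]methyl}oxolan-3-yl]methanol | COc1cc(C[C@@H]2CO[C@@H](c3ccc(O[Si](C(C)C)(C(C)C)C(C)C)c(OC)c3)[C@@H]2CO)ccc1O[Si](C(C)C)(C(C)C)C(C)C | intermediate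
12 | caffeic acid, (2E)-3-(3,4-dihydroxyphenyl)prop-2-enoic acid | OC(=O)/C=C/c1ccc(O)c(O)c1 | starting material
13 | tert-butyldimethylsilyl (2E)-3-[3,4-bis(tert-butyldimethylsilyloxy)phenyl]prop-2-enoate | CC(C)(C)[Si](C)(C)OC(=O)/C=C/c1ccc(O[Si](C)(C)C(C)(C)C)c(O[Si](C)(C)C(C)(C)C)c1 | intermediate
14 | (2E)-3-[3,4-bis(tert-butyldimethylsilyloxy)phenyl]prop-2-enoic acid | OC(=O)/C=C/c1ccc(O[Si](C)(C)C(C)(C)C)c(O[Si](C)(C)C(C)(C)C)c1 | intermediate
15 | [(2R,3S,4S)-2-[3-methoxy-4-(triisopropylsilyloxy)phenyl]-4-{[3-methoxy-4-(triisopropylsilyloxy)phenyl]methyl}oxolan-3-yl]methyl (2E)-3-[3,4-bis(tert-butyldimethylsilyloxy)phenyl]prop-2-enoate | COc1cc(C[C@@H]2CO[C@@H](c3ccc(O[Si](C(C)C)(C(C)C)C(C)C)c(OC)c3)[C@@H]2COC(=O)/C=C/c2ccc(O[Si](C)(C)C(C)(C)C)c(O[Si](C)(C)C(C)(C)C)c2)ccc1O[Si](C(C)C)(C(C)C)C(C)C | intermediate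
16 | [(2R,3S,4S)-2-(4-hydroxy-3-methoxyphenyl)-4-[(4-hydroxy-3-methoxyphenyl)methyl]oxolan-3-yl]methyl (2E)-3-(3,4-dihydroxyphenyl)prop-2-enoate | COc1cc(C[C@@H]2CO[C@@H](c3ccc(O)c(OC)c3)[C@@H]2COC(=O)/C=C/c2ccc(O)c(O)c2)ccc1O | target

**Count and risks**

Total step count: 11. Longest linear sequence: 7 steps (1, 2, 3, 7, 8, 10, 11).

Steps most likely to fail:

Step 8. The β-titanoxy radical may be reduced by a second Cp2TiCl before it closes, which ends in deoxygenation to the allyl ether, and facial control in the closure may be only moderate. The fallback sets out from 9 and comes back at 11. The oxirane of 9 is opened at its CH2 terminus by pivalate (CsOPiv, PivOH, DMF, 80 °C) to give the hydroxy pivalate F1. The secondary hydroxyl is converted with PhOC(S)Cl, pyridine and DMAP into the O-phenyl thionocarbonate F2. Bu3SnH and AIBN in benzene at 80 °C, with syringe-pump addition, generate the same C3 radical with no metal reductant present, and it closes 5-exo to the oxolane pivalate F3. i-Bu2AlH then removes the pivalate to give 11.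

Step 3. Discrimination between the enantiomers of an aryl vinyl carbinol may be insufficient, and the electron-rich benzylic epoxy alcohol may be opened by titanium alkoxides during the slow reaction, eroding both optical purity and material. The fallback sets out from 3 and comes back at 4. Lipase acylation (Candida antarctica lipase B, vinyl acetate) should convert the (R)-enantiomer into the (R)-acetate F4, which is separated from the unreacted (S)-alcohol and cleaved with i-Bu2AlH to the (R)-carbinol F5. F5 is then epoxidized to full conversion with Ti(OiPr)4, L-(+)-diisopropyl tartrate and t-BuOOH in the matched sense, so that the enzyme and not the epoxidation sets the absolute configuration.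

Step 7. The epoxy alkoxide may undergo Payne rearrangement, and the electron-rich cinnamyl bromide may ionize or decompose before substitution occurs. The fallback sets out from 7 and 4 and comes back at 9, bypassing 8. Alcohol 7 is acetylated (Ac2O, pyridine) to the cinnamyl acetate F6. F6 is coupled with the zinc alkoxide of 4 (Et2Zn) under Pd(OAc)2/phosphine catalysis, an allylic etherification through a π-allyl complex of divalent palladium formed from zerovalent palladium. Attack at the unsubstituted terminus should give 9 without strong base.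

**Further compounds**

F1 | step 8 | (2R,3S)-2-hydroxy-3-[3-methoxy-4-(triisopropylsilyloxy)phenyl]-3-{[(2E)-3-[3-methoxy-4-(triisopropylsilyloxy)phenyl]prop-2-en-1-yl]oxy}propyl 2,2-dimethylpropanoate | CC(C)(C)C(=O)OC[C@@H](O)[C@@H](OC/C=C/c1ccc(O[Si](C(C)C)(C(C)C)C(C)C)c(OC)c1)c1ccc(O[Si](C(C)C)(C(C)C)C(C)C)c(OC)c1
F2 | step 8 | (2R,3S)-3-[3-methoxy-4-(triisopropylsilyloxy)phenyl]-3-{[(2E)-3-[3-methoxy-4-(triisopropylsilyloxy)phenyl]prop-2-en-1-yl]oxy}-2-[(phenoxycarbonothioyl)oxy]propyl 2,2-dimethylpropanoate | CC(C)(C)C(=O)OC[C@@H](OC(=S)Oc1ccccc1)[C@@H](OC/C=C/c1ccc(O[Si](C(C)C)(C(C)C)C(C)C)c(OC)c1)c1ccc(O[Si](C(C)C)(C(C)C)C(C)C)c(OC)c1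
F3 | step 8 | [(2R,3S,4S)-2-[3-methoxy-4-(triisopropylsilyloxy)phenyl]-4-{[3-methoxy-4-(triisopropylsilyloxy)phenyl]methyl}oxolan-3-yl]methyl 2,2-dimethylpropanoate | COc1cc(C[C@@H]2CO[C@@H](c3ccc(O[Si](C(C)C)(C(C)C)C(C)C)c(OC)c3)[C@@H]2COC(=O)C(C)(C)C)ccc1O[Si](C(C)C)(C(C)C)C(C)C
F4 | step 3 | (1R)-1-[3-methoxy-4-(triisopropylsilyloxy)phenyl]prop-2-en-1-yl acetate | C=C[C@@H](OC(C)=O)c1ccc(O[Si](C(C)C)(C(C)C)C(C)C)c(OC)c1
F5 | step 3 | (1R)-1-[3-methoxy-4-(triisopropylsilyloxy)phenyl]prop-2-en-1-ol | C=C[C@@H](O)c1ccc(O[Si](C(C)C)(C(C)C)C(C)C)c(OC)c1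
F6 | step 7 | (2E)-3-[3-methoxy-4-(triisopropylsilyloxy)phenyl]prop-2-en-1-yl acetate | CC(=O)OC/C=C/c1ccc(O[Si](C(C)C)(C(C)C)C(C)C)c(OC)c1
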